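## Retrosynthetic overview
1. Gericudranin E (5) is cut at the CH2–C1'' bond of the diarylmethane. This gives an A-ring o-quinone methide (C6=CH2, generated with light) and 4-hydroxyphenylboronic acid (4).
2. The o-quinone methide comes from the C6 Mannich base 3. Its C6–CH2 bond is made from (+)-aromadendrin (1) and aminal 2, and this step fixes the 6- rather than 8-regiochemistry.
3. Both stereocentres (2R,3R) are bought in 1 and are never touched.
4. Ring order: no ring is built. Rings A, C and B arrive assembled in 1; ring D arrives preformed in 4 and is attached last.
5. The route has two steps and no protecting groups. A one-step direct hydroxybenzylation cannot tell C6 from C8, so two steps is the shortest sequence with regiocontrol at both ends of the CH2 bridge.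

Assumption: natural (+)-(2R,3R)-aromadendrin (dihydrokaempferol), sold enantiopure as a plant isolate, is the purchased chiral starting material.

## Route

**Step 1**
Reactants: 1, (+)-aromadendrin, (2R,3R)-3,5,7-trihydroxy-2-(4-hydroxyphenyl)chroman-4-one; 2, bis(dimethylamino)methane
Product: 3, (2R,3R)-6-[(dimethylamino)methyl]-3,5,7-trihydroxy-2-(4-hydroxyphenyl)chroman-4-one (C6 Mannich base, 2,3-trans)
Conditions: 2 (1.05 equiv), i-PrOH (0.1 M), Ar, dark, 20 °C, 12–16 h; filter the precipitated zwitterion and wash with cold i-PrOH/Et2O
Reagents that add atoms: bis(dimethylamino)methane, CN(C)CN(C)C (delivers CH2NMe2)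
Why: This is a Mannich aminomethylation (SEAr) in which the acidic 7-OH ionises the aminal to Me2N+=CH2, only the phloroglucinol-type A ring is nucleophilic enough to trap it, the carbon flanked by both hydroxyls (C6) reacts first in 5,7-dihydroxyflavanon(ol)s, and the O–H···N-bonded zwitterionic mono-adduct precipitates before C8 can react; no stereocentre is formed, and the O2-free, room-temperature, weakly basic conditions leave C2/C3 as (2R,3R).

**Step 2**
Reactants: 3, C6 Mannich base; 4, 4-hydroxyphenylboronic acid
Product: 5, gericudranin E, (2R,3R)-3,5,7-trihydroxy-6-(4-hydroxybenzyl)-2-(4-hydroxyphenyl)chroman-4-one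
Conditions: 4 (2.0 equiv), 4 Å MS, MeCN/HFIP 4:1 (2 mM in 3), Ar, dark 30 min; then hν 350–365 nm (LED, borosilicate), 15 °C, 2–6 h (HPLC control); pH 5 aqueous work-up, C18 chromatography
Reagents that add atoms: 4-hydroxyphenylboronic acid, OB(O)c1ccc(O)cc1 (delivers the 4-hydroxyphenyl ring; boron leaves as B(OH)3 and the amine as Me2NH)
Why: Proposed new method: a light-triggered deaminative aryl transfer ("photo-Petasis-type" benzylic arylation) in which 3 and 4 first condense in the dark to a cyclic O–B(−)(Ar)(OH)–N(+)Me2 chelate (a phenolate-like donor with an ammonium-like leaving group); selective excitation of the acylphloroglucinol chromophore (4 is transparent above 300 nm) drives ortho-benzylic C–N heterolysis to a push–pull o-quinone methide (C6=CH2) whose oxygen stays bound to tetracoordinate boron, and the electron-rich 4-hydroxyphenyl group then migrates from boron (ipso carbon) to the exocyclic CH2 through a six-membered transition state, re-aromatising ring A, so the bond can form only between CH2 and C1'' (no ortho/para or O-alkyl isomers); HFIP stabilises the ion pair, is non-nucleophilic and buffers the liberated Me2NH, product 5 has no leaving group and dissipates light harmlessly by 5-OH→O=C4 proton transfer, and working at 15 °C instead of the ≥80–100 °C of a thermal retro-Mannich keeps the heat- and base-labile C2 centre (4'-OH-assisted ring opening) and C3 intact, with no new stereocentre formed; the closest known reaction types are photodeamination of o-hydroxybenzylamines and their ammonium salts to o-quinone methides (trapped so far by O-, N- and S-nucleophiles and enol ethers) and thermal Petasis-type addition of aryl or alkenyl boronates to o-quinone methides.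

## Compound list
1 | (+)-aromadendrin, (2R,3R)-dihydrokaempferol | O=C1c2c(cc(O)cc2O)O[C@H](c2ccc(O)cc2)[C@H]1O | starting material
2 | bis(dimethylamino)methane | CN(C)CN(C)C | starting material
3 | (2R,3R)-6-[(dimethylamino)methyl]aromadendrin | O=C1c2c(cc(O)c(CN(C)C)c2O)O[C@H](c2ccc(O)cc2)[C@H]1O | intermediate
4 | 4-hydroxyphenylboronic acid | OB(O)c1ccc(O)cc1 | starting material
5 | gericudranin E, (2R,3R)-6-(4-hydroxybenzyl)aromadendrin | O=C1c2c(cc(O)c(Cc3ccc(O)cc3)c2O)O[C@H](c2ccc(O)cc2)[C@H]1O | target

## Summary
Total step count: 2. Longest linear sequence: 2.

Most likely failures. The route has only two steps, so both are ranked, and step 2 appears twice for its two independent failure points.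

1. **Step 2, o-quinone methide generation (proposed new step).**
   - Risk: ultrafast 5-OH→O=C4 excited-state proton transfer may drain the excited state before C–N heterolysis, giving negligible conversion.
   - Fallback (known chemistry, different disconnection): make the C6–CH2 bond directly by acid-catalysed Friedel–Crafts hydroxybenzylation of 1 with 4-hydroxybenzyl alcohol (cat. p-TsOH, dioxane, 40 °C). Separate the 6-, 8- and 6,8-products by reverse-phase HPLC.
2. **Step 1, Mannich reaction.**
   - Risk: C6/C8 mixtures, bis-aminomethylation, or amine-induced C2 epimerisation or oxidation to the flavonol.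
   - Fallback: halogen-based regiocontrol.
     - 3,7,4'-Tri-O-acetylation of 1, which leaves the chelated 5-OH free.
     - 5-OH-directed ortho-iodination at C6 (BnMe3N·ICl2, CaCO3).
     - Pd-catalysed Negishi coupling with 4-acetoxybenzylzinc chloride.
     - Acidic methanolysis of the acetates.
3. **Step 2, aryl transfer.**
   - Risk: the quinone methide is captured by C8 of a second flavanonol, giving methylene-bridged dimers faster than boron delivers the aryl group.
   - Fallback: drop quinone methide chemistry but keep the C6 handle.
     - Acetolysis of 3 (Ac2O) to the peracetylated 6-acetoxymethyl derivative.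
     - Pd-catalysed benzylic Suzuki–Miyaura coupling with 4-acetoxyphenylboronic acid.
     - Acidic methanolysis of the acetates.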